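## Plan

- Retrosynthetic cuts, in order: the O1–C2 bond of the pyranone ring (made last), the C4–C4a aryl ketone bond, the C8–CH2 aryl–alkyl bond, and the Cα–CH2(prenyl) bond of the side chain.
- Enabling feature: the free 4'-OH of ring B is para to C2 (with the 2'-OMe ortho), so C2 is the exocyclic carbon of a latent para-quinone methide. The ring-A oxygen at C8a sits six atoms away on a chelated 2-acylphenol, and its other ortho oxygen (C5) is capped as OMe.
- Forward: Evans deconjugative prenylation gives (S)-lavandulyl iodide; Negishi coupling attaches it to a 2-iodo-5-methoxyresorcinol bis-MOM ether; epoxidation and hydride opening give the tertiary alcohol.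
- Ortho-lithiation and acylation with a B-ring Weinreb amide give the open-chain dihydrochalcone. After MOM removal, the pyranone ring (the only ring formed) is closed last by oxidative C–H/O–H coupling.
- Stereochemistry: the side-chain centre comes from the (S)-4-benzyloxazolidinone auxiliary; C2 comes from a chiral phosphoric acid in the ring closure, with no later step that could scramble it.

Key step: step 15

Assumption: the sense of induction of the chiral phosphoric acid in step 15 cannot be assigned in advance. (R)-TRIP is written, and its enantiomer is used instead if a first experiment shows the (2R)-epimer to predominate.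

## Route

Step 1
Reactants: 1 (S)-4-benzyl-1,3-oxazolidin-2-one; 2 3-methylbut-2-enoyl chloride
Product: 4 (4S)-4-benzyl-3-(3-methylbut-2-enoyl)-1,3-oxazolidin-2-one, via lithium oxazolidinide 3 (not isolated)
Conditions: n-BuLi, THF, −78 °C; then 2, −78 → 0 °C
Reagents that add atoms: none
Why: N-acylation of the lithiated Evans auxiliary by the acid chloride is a standard imide synthesis and creates no new stereocentre.

Step 2
Reactants: 4 (4S)-4-benzyl-3-(3-methylbut-2-enoyl)-1,3-oxazolidin-2-one; 5 1-bromo-3-methylbut-2-ene (prenyl bromide)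
Product: 7 (4S)-4-benzyl-3-[(2S)-5-methyl-2-(prop-1-en-2-yl)hex-4-enoyl]-1,3-oxazolidin-2-one, via sodium (Z)-dienolate 6 (not isolated)
Conditions: NaHMDS, THF, −78 °C; then 5, −78 → −40 °C
Reagents that add atoms: none
Why: γ-Deprotonation of the s-cis enoyl imide gives the chelated (Z)-dienolate, which is alkylated at the α-carbon on the face opposite the benzyl group (Evans asymmetric alkylation in its deconjugative form); this sets the (2S) centre that becomes the (R) centre of the side chain and leaves the isopropenyl group in place.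

Step 3
Reactants: 7 (4S)-4-benzyl-3-[(2S)-5-methyl-2-(prop-1-en-2-yl)hex-4-enoyl]-1,3-oxazolidin-2-one
Product: 8 (2S)-5-methyl-2-(prop-1-en-2-yl)hex-4-en-1-ol ((S)-lavandulol)
Conditions: LiBH4, H2O (1.1 equiv), Et2O, 0 °C
Reagents that add atoms: none
Why: Reductive cleavage of the N-acyloxazolidinone with LiBH4 should give the primary alcohol at 0 °C without touching the alkenes or epimerising the α-centre, and it returns the auxiliary.

Step 4
Reactants: 8 (2S)-5-methyl-2-(prop-1-en-2-yl)hex-4-en-1-ol
Product: 9 (3S)-3-(iodomethyl)-2,6-dimethylhepta-1,5-diene ((S)-lavandulyl iodide)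
Conditions: PPh3, I2, imidazole, CH2Cl2, 0 °C
Reagents that add atoms: iodine, II
Why: Appel iodination of the primary alcohol proceeds by SN2 at CH2, so the adjacent stereocentre is not involved.

Step 5
Reactants: 10 5-methoxybenzene-1,3-diol
Product: 11 1-methoxy-3,5-bis(methoxymethoxy)benzene
Conditions: MOMCl, i-Pr2NEt, CH2Cl2, 0 °C → rt
Reagents that add atoms: chloromethyl methyl ether, COCCl
Why: O-Alkylation of both phenols with MOMCl installs acetal groups that protect the future 7-OH and O1 and later direct ortho-lithiation.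

Step 6
Reactants: 11 1-methoxy-3,5-bis(methoxymethoxy)benzene
Product: 13 2-iodo-5-methoxy-1,3-bis(methoxymethoxy)benzene, via aryllithium 12 (not isolated)
Conditions: n-BuLi, THF, 0 °C; then I2, −78 °C → rt
Reagents that add atoms: iodine, II
Why: Directed ortho-metalation should occur at the carbon flanked by the two OMOM groups, which are stronger and cooperative directors compared with OMe, and iodinolysis of the aryllithium gives the iodide.

Step 7
Reactants: 9 (3S)-3-(iodomethyl)-2,6-dimethylhepta-1,5-diene; 13 2-iodo-5-methoxy-1,3-bis(methoxymethoxy)benzene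
Product: 15 5-methoxy-1,3-bis(methoxymethoxy)-2-[(2R)-5-methyl-2-(prop-1-en-2-yl)hex-4-en-1-yl]benzene, via alkylzinc iodide 14 (not isolated)
Conditions: Zn dust (activated), LiCl, THF, 40 °C; then 13, Pd(OAc)2 (cat.), SPhos (cat.), THF, 50 °C
Reagents that add atoms: none
Why: Zinc insertion into the primary iodide (Knochel conditions) followed by Pd/SPhos-catalysed Negishi sp3–sp2 coupling with the di-ortho-alkoxy aryl iodide joins the side chain at the future C8; the stereocentre is β to zinc and is not involved.

Step 8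
Reactants: 15 5-methoxy-1,3-bis(methoxymethoxy)-2-[(2R)-5-methyl-2-(prop-1-en-2-yl)hex-4-en-1-yl]benzene
Product: 16 2-{(2S)-2-[(3,3-dimethyloxiran-2-yl)methyl]-3-methylbut-3-en-1-yl}-5-methoxy-1,3-bis(methoxymethoxy)benzene (both oxirane epimers; same spatial arrangement at the side-chain centre, the descriptor changes only through CIP priorities)
Conditions: mCPBA (1.05 equiv), NaHCO3, CH2Cl2, 0 °C
Reagents that add atoms: meta-chloroperoxybenzoic acid, O=C(OO)c1cccc(Cl)c1
Why: Prilezhaev epoxidation should select the more nucleophilic trisubstituted prenyl alkene over the 1,1-disubstituted isopropenyl group with one equivalent of buffered peracid; the new oxirane stereocentre is irrelevant because step 9 removes it.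

Step 9
Reactants: 16 2-{(2S)-2-[(3,3-dimethyloxiran-2-yl)methyl]-3-methylbut-3-en-1-yl}-5-methoxy-1,3-bis(methoxymethoxy)benzene
Product: 17 (5R)-6-[4-methoxy-2,6-bis(methoxymethoxy)phenyl]-2-methyl-5-(prop-1-en-2-yl)hexan-2-ol
Conditions: LiAlH4, THF, 0 → 40 °C
Reagents that add atoms: none
Why: Hydride opens the trisubstituted epoxide by SN2 at the less substituted carbon, giving the tertiary alcohol (overall Markovnikov hydration of the prenyl alkene) and erasing the oxirane stereocentre; MOM ethers and the isopropenyl group are inert.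

Step 10
Reactants: 18 4-hydroxy-2-methoxybenzaldehyde
Product: 19 2-methoxy-4-(methoxymethoxy)benzaldehyde
Conditions: MOMCl, i-Pr2NEt, CH2Cl2, 0 °C → rt
Reagents that add atoms: chloromethyl methyl ether, COCCl
Why: O-Alkylation of the phenol with MOMCl masks the acidic B-ring hydroxyl for the organolithium step.

Step 11
Reactants: 19 2-methoxy-4-(methoxymethoxy)benzaldehyde; 20 diethyl {2-[methoxy(methyl)amino]-2-oxoethyl}phosphonate
Product: 22 (2E)-N-methoxy-3-[2-methoxy-4-(methoxymethoxy)phenyl]-N-methylprop-2-enamide, via sodium phosphonate carbanion 21 (not isolated)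
Conditions: NaH, THF, 0 °C; then 19, 0 °C → rt
Reagents that add atoms: none
Why: Horner–Wadsworth–Emmons olefination with the stabilised Weinreb-amide phosphonate should give the (E)-enamide.

Step 12
Reactants: 22 (2E)-N-methoxy-3-[2-methoxy-4-(methoxymethoxy)phenyl]-N-methylprop-2-enamide
Product: 23 N-methoxy-3-[2-methoxy-4-(methoxymethoxy)phenyl]-N-methylpropanamide
Conditions: H2 (1 atm), 10% Pd/C, EtOAc, rt
Reagents that add atoms: none
Why: Catalytic hydrogenation saturates the conjugated alkene; the aryl MOM ether and, at 1 atm with short contact time, the amide N–O bond should survive.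

Step 13
Reactants: 17 (5R)-6-[4-methoxy-2,6-bis(methoxymethoxy)phenyl]-2-methyl-5-(prop-1-en-2-yl)hexan-2-ol; 23 N-methoxy-3-[2-methoxy-4-(methoxymethoxy)phenyl]-N-methylpropanamide
Product: 26 1-{3-[(2R)-5-hydroxy-5-methyl-2-(prop-1-en-2-yl)hexyl]-6-methoxy-2,4-bis(methoxymethoxy)phenyl}-3-[2-methoxy-4-(methoxymethoxy)phenyl]propan-1-one, via dilithio species 24 (not isolated), via tetrahedral lithium hemiaminal 25 (not isolated)
Conditions: n-BuLi (2.1 equiv), TMEDA, THF, 0 °C; then 23, −78 → 0 °C; then H2O
Reagents that add atoms: none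
Why: The first equivalent of n-BuLi forms the lithium alkoxide and the second effects directed ortho-metalation between OMOM and OMe (the two open ring positions are equivalent); the aryllithium adds once to the Weinreb amide through the chelated tetrahedral intermediate, which collapses to the ketone on work-up (Weinreb ketone synthesis).

Step 14
Reactants: 26 1-{3-[(2R)-5-hydroxy-5-methyl-2-(prop-1-en-2-yl)hexyl]-6-methoxy-2,4-bis(methoxymethoxy)phenyl}-3-[2-methoxy-4-(methoxymethoxy)phenyl]propan-1-one
Product: 27 1-{2,4-dihydroxy-3-[(2R)-5-hydroxy-5-methyl-2-(prop-1-en-2-yl)hexyl]-6-methoxyphenyl}-3-(4-hydroxy-2-methoxyphenyl)propan-1-one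
Conditions: ZnBr2, n-PrSH, CH2Cl2, 0 °C → rt, short reaction time
Reagents that add atoms: none
Why: ZnBr2/n-PrSH cleaves aryl MOM ethers within minutes by Lewis-acid activation and thiol capture of the methoxymethyl cation, which should spare the tertiary alcohol, the isopropenyl group and the ketone; no C2 stereocentre exists yet.

Step 15
Reactants: 27 1-{2,4-dihydroxy-3-[(2R)-5-hydroxy-5-methyl-2-(prop-1-en-2-yl)hexyl]-6-methoxyphenyl}-3-(4-hydroxy-2-methoxyphenyl)propan-1-one
Product: 29 (2S)-7-hydroxy-2-(4-hydroxy-2-methoxyphenyl)-8-[(2R)-5-hydroxy-5-methyl-2-(prop-1-en-2-yl)hexyl]-5-methoxy-2,3-dihydro-4H-chromen-4-one, via para-quinone methide 28 (not isolated)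
Conditions: DDQ (1.05 equiv, slow addition), (R)-TRIP (10 mol %), 4 Å MS, CH2Cl2–toluene, −40 °C; quench cold with aq. sodium ascorbate
Reagents that add atoms: none
Why: Proposed new method: DDQ removes hydride, through the phenol charge-transfer complex, from the ring-B benzylic CH2 of 27 (para to the free 4-OH, ortho to OMe) to give para-quinone methide 28 and the hydroquinone; the chiral phosphoric acid then binds the quinone-methide carbonyl through P–OH and the ring-A C2' hydroxyl through P=O and delivers that oxygen to the exocyclic methide carbon, re-aromatising ring B. The closest known reaction types are the DDQ-mediated oxidative cyclisation of 2'-hydroxydihydrochalcones and the phosphoric-acid-catalysed enantioselective 1,6-addition of heteroatom nucleophiles to para-quinone methides generated in situ. The pyranone ring closes in the 6-exo-trig mode, since the methide C=C lies outside the new ring. The C2 stereocentre is set by the catalyst, whose 3,3'-aryl pocket differentiates the two faces of the planar methide carbon; the side-chain centre is too remote to interfere, so the step is catalyst-controlled. Chemoselectivity rests on ring B being the only non-acylated and most electron-rich phenol (ring A is a chelated acylphloroglucinol); regioselectivity rests on the C5 OMe group, which leaves a single ortho hydroxyl; kinetic control rests on low temperature and slow addition of one equivalent of oxidant, so that oxidation of the product C2–H and tautomerisation of 28 to the chalcone should not compete.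

## Compound list

1 | (S)-4-benzyl-1,3-oxazolidin-2-one | O=C1N[C@@H](Cc2ccccc2)CO1 | starting material
2 | 3-methylbut-2-enoyl chloride | CC(C)=CC(=O)Cl | starting material
3 | lithium salt of (S)-4-benzyl-1,3-oxazolidin-2-one | [Li]N1[C@@H](Cc2ccccc2)COC1=O | intermediate
4 | (4S)-4-benzyl-3-(3-methylbut-2-enoyl)-1,3-oxazolidin-2-one | CC(C)=CC(=O)N1[C@@H](Cc2ccccc2)COC1=O | intermediate
5 | 1-bromo-3-methylbut-2-ene | CC(C)=CCBr | starting material
6 | sodium (Z)-dienolate of 4 | C=C(C)/C=C(\O[Na])N1[C@@H](Cc2ccccc2)COC1=O | intermediate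
7 | (4S)-4-benzyl-3-[(2S)-5-methyl-2-(prop-1-en-2-yl)hex-4-enoyl]-1,3-oxazolidin-2-one | C=C(C)[C@H](CC=C(C)C)C(=O)N1[C@@H](Cc2ccccc2)COC1=O | intermediate
8 | (2S)-5-methyl-2-(prop-1-en-2-yl)hex-4-en-1-ol | C=C(C)[C@H](CC=C(C)C)CO | intermediate
9 | (3S)-3-(iodomethyl)-2,6-dimethylhepta-1,5-diene | C=C(C)[C@H](CC=C(C)C)CI | intermediate
10 | 5-methoxybenzene-1,3-diol | COc1cc(O)cc(O)c1 | starting material
11 | 1-methoxy-3,5-bis(methoxymethoxy)benzene | COCOc1cc(OC)cc(OCOC)c1 | intermediate
12 | [4-methoxy-2,6-bis(methoxymethoxy)phenyl]lithium | [Li]c1c(OCOC)cc(OC)cc1OCOC | intermediate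
13 | 2-iodo-5-methoxy-1,3-bis(methoxymethoxy)benzene | COCOc1cc(OC)cc(OCOC)c1I | intermediate
14 | [(2S)-5-methyl-2-(prop-1-en-2-yl)hex-4-en-1-yl]zinc iodide | C=C(C)[C@H](CC=C(C)C)C[Zn]I | intermediate
15 | 5-methoxy-1,3-bis(methoxymethoxy)-2-[(2R)-5-methyl-2-(prop-1-en-2-yl)hex-4-en-1-yl]benzene | C=C(C)[C@H](CC=C(C)C)Cc1c(OCOC)cc(OC)cc1OCOC | intermediate
16 | 2-{(2S)-2-[(3,3-dimethyloxiran-2-yl)methyl]-3-methylbut-3-en-1-yl}-5-methoxy-1,3-bis(methoxymethoxy)benzene (oxirane epimers) | C=C(C)[C@H](CC1OC1(C)C)Cc1c(OCOC)cc(OC)cc1OCOC | intermediate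
17 | (5R)-6-[4-methoxy-2,6-bis(methoxymethoxy)phenyl]-2-methyl-5-(prop-1-en-2-yl)hexan-2-ol | C=C(C)[C@H](CCC(C)(C)O)Cc1c(OCOC)cc(OC)cc1OCOC | intermediate
18 | 4-hydroxy-2-methoxybenzaldehyde | COc1cc(O)ccc1C=O | starting material
19 | 2-methoxy-4-(methoxymethoxy)benzaldehyde | COCOc1ccc(C=O)c(OC)c1 | intermediate
20 | diethyl {2-[methoxy(methyl)amino]-2-oxoethyl}phosphonate | CCOP(=O)(CC(=O)N(C)OC)OCC | starting material
21 | sodium salt of the carbanion of 20 | [Na+].CCOP(=O)([CH-]C(=O)N(C)OC)OCC | intermediate
22 | (2E)-N-methoxy-3-[2-methoxy-4-(methoxymethoxy)phenyl]-N-methylprop-2-enamide | COCOc1ccc(/C=C/C(=O)N(C)OC)c(OC)c1 | intermediate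
23 | N-methoxy-3-[2-methoxy-4-(methoxymethoxy)phenyl]-N-methylpropanamide | COCOc1ccc(CCC(=O)N(C)OC)c(OC)c1 | intermediate
24 | {3-[(2R)-5-(lithiooxy)-5-methyl-2-(prop-1-en-2-yl)hexyl]-6-methoxy-2,4-bis(methoxymethoxy)phenyl}lithium | C=C(C)[C@H](CCC(C)(C)O[Li])Cc1c(OCOC)cc(OC)c([Li])c1OCOC | intermediate
25 | dilithium salt of the tetrahedral adduct of 24 and 23 (both epimers at the hemiaminal carbon) | C=C(C)[C@H](CCC(C)(C)O[Li])Cc1c(OCOC)cc(OC)c(C(O[Li])(CCc2ccc(OCOC)cc2OC)N(C)OC)c1OCOC | intermediate
26 | 1-{3-[(2R)-5-hydroxy-5-methyl-2-(prop-1-en-2-yl)hexyl]-6-methoxy-2,4-bis(methoxymethoxy)phenyl}-3-[2-methoxy-4-(methoxymethoxy)phenyl]propan-1-one | C=C(C)[C@H](CCC(C)(C)O)Cc1c(OCOC)cc(OC)c(C(=O)CCc2ccc(OCOC)cc2OC)c1OCOC | intermediate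
27 | 1-{2,4-dihydroxy-3-[(2R)-5-hydroxy-5-methyl-2-(prop-1-en-2-yl)hexyl]-6-methoxyphenyl}-3-(4-hydroxy-2-methoxyphenyl)propan-1-one | C=C(C)[C@H](CCC(C)(C)O)Cc1c(O)cc(OC)c(C(=O)CCc2ccc(O)cc2OC)c1O | intermediate
28 | 4-(3-{2,4-dihydroxy-3-[(2R)-5-hydroxy-5-methyl-2-(prop-1-en-2-yl)hexyl]-6-methoxyphenyl}-3-oxopropylidene)-3-methoxycyclohexa-2,5-dien-1-one (alkene geometry undefined) | C=C(C)[C@H](CCC(C)(C)O)Cc1c(O)cc(OC)c(C(=O)CC=C2C=CC(=O)C=C2OC)c1O | intermediate
29 | (2S)-7-hydroxy-2-(4-hydroxy-2-methoxyphenyl)-8-[(2R)-5-hydroxy-5-methyl-2-(prop-1-en-2-yl)hexyl]-5-methoxy-2,3-dihydro-4H-chromen-4-one | C=C(C)[C@H](CCC(C)(C)O)Cc1c(O)cc(OC)c2c1O[C@H](c1ccc(O)cc1OC)CC2=O | target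

## Step count

Total steps: 15. Longest linear sequence: 10 steps (1, 2, 3, 4, 7, 8, 9, 13, 14, 15).

## Steps most likely to fail

**Step 15 (bears the label "Proposed new method:").** Three processes may defeat it: poor facial selectivity at the methide carbon, tautomerisation of the quinone methide to the open-chain enone before closure, and competing oxidation of ring A or of the product C2–H. The fallback uses only classical chemistry with no oxidant; it sets out from 17 and 19 and comes back at 29. Aryllithium 24, generated from 17 as in step 13, is acylated with N-methoxy-N-methylacetamide to 1-{3-[(2R)-5-hydroxy-5-methyl-2-(prop-1-en-2-yl)hexyl]-6-methoxy-2,4-bis(methoxymethoxy)phenyl}ethan-1-one F1. Claisen–Schmidt condensation of F1 with aldehyde 19 (KOH, EtOH–H2O, rt) should give the tris-MOM chalcone F2. The MOM groups are removed with dilute HCl in MeOH at rt (thiol-free because of the enone) to give the 2'-hydroxychalcone F3. F3 is then closed under the classical chalcone–flavanone isomerisation conditions (NaOAc, EtOH, reflux) to 29 together with its (2R)-epimer F4. The two are diastereomers and are separated by preparative HPLC on a chiral phase; F4 is returned to the isomerisation conditions, where ring opening and reclosure re-equilibrate C2.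

**Step 7.** Slow or incomplete zinc insertion, rearrangement of the homoallylic organometallic, or β-hydride elimination at palladium in the hindered coupling may erode the sp3–sp2 union. The fallback reverses the roles of the partners; it sets out from 11 and 9 and comes back at 15. Aryllithium 12, made from 11 as in step 6, is alkylated directly by iodide 9 in THF–DMPU with catalytic CuI at −78 → 0 °C, a classical SN2 alkylation of a 2,6-dialkoxyaryllithium. No new isolable compound arises on this path.

**Step 13.** Proton transfer from the α-CH2 of the Weinreb amide to the hindered aryllithium (enolisation instead of addition), or incomplete metalation in the presence of the lithium alkoxide, may stall the acylation. The fallback uses a more electrophilic partner and adjusts the oxidation level afterwards; it sets out from 23 and 17 and comes back at 26. Amide 23 is reduced with DIBAL-H (−78 °C) to 3-[2-methoxy-4-(methoxymethoxy)phenyl]propanal F5. Aryllithium 24 from 17 adds to F5 to give the secondary benzylic carbinol F6 as a mixture of carbinol epimers. Dess–Martin oxidation (NaHCO3, CH2Cl2) of F6 should give ketone 26, the tertiary alcohol being inert.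

## Further compounds

F1 | step 15 | 1-{3-[(2R)-5-hydroxy-5-methyl-2-(prop-1-en-2-yl)hexyl]-6-methoxy-2,4-bis(methoxymethoxy)phenyl}ethan-1-one | C=C(C)[C@H](CCC(C)(C)O)Cc1c(OCOC)cc(OC)c(C(C)=O)c1OCOC
F2 | step 15 | (2E)-1-{3-[(2R)-5-hydroxy-5-methyl-2-(prop-1-en-2-yl)hexyl]-6-methoxy-2,4-bis(methoxymethoxy)phenyl}-3-[2-methoxy-4-(methoxymethoxy)phenyl]prop-2-en-1-one | C=C(C)[C@H](CCC(C)(C)O)Cc1c(OCOC)cc(OC)c(C(=O)/C=C/c2ccc(OCOC)cc2OC)c1OCOC
F3 | step 15 | (2E)-1-{2,4-dihydroxy-3-[(2R)-5-hydroxy-5-methyl-2-(prop-1-en-2-yl)hexyl]-6-methoxyphenyl}-3-(4-hydroxy-2-methoxyphenyl)prop-2-en-1-one | C=C(C)[C@H](CCC(C)(C)O)Cc1c(O)cc(OC)c(C(=O)/C=C/c2ccc(O)cc2OC)c1O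
F4 | step 15 | (2R)-7-hydroxy-2-(4-hydroxy-2-methoxyphenyl)-8-[(2R)-5-hydroxy-5-methyl-2-(prop-1-en-2-yl)hexyl]-5-methoxy-2,3-dihydro-4H-chromen-4-one | C=C(C)[C@H](CCC(C)(C)O)Cc1c(O)cc(OC)c2c1O[C@@H](c1ccc(O)cc1OC)CC2=O
F0 | step 7 | none | none
F5 | step 13 | 3-[2-methoxy-4-(methoxymethoxy)phenyl]propanal | COCOc1ccc(CCC=O)c(OC)c1
F6 | step 13 | (5R)-6-{3-[1-hydroxy-3-(2-methoxy-4-(methoxymethoxy)phenyl)propyl]-4-methoxy-2,6-bis(methoxymethoxy)phenyl}-2-methyl-5-(prop-1-en-2-yl)hexan-2-ol (carbinol epimers) | C=C(C)[C@H](CCC(C)(C)O)Cc1c(OCOC)cc(OC)c(C(O)CCc2ccc(OCOC)cc2OC)c1OCOC
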